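**Convention.** Atoms carry germacrane numbers: C1–C10 form the ten-membered ring, C12 is the lactone carbonyl, C11 bears the acetoxymethyl carbon C13, C14 is the methyl on C10, C15 the methyl on C4. Ring B is the cyclohexane C1, C10, C9, C8, C7, C6 of the bicyclic intermediates. TBS = tert-butyldimethylsilyl.

## The problem

Target 25 is a ten-membered carbocycle fused through C6–C7 to a butenolide whose γ-carbon C6 also carries the enol-lactone double bond C5=C6, with C4 cis to the lactone oxygen and trans to C7 in the ring. It bears a C1 ketone, a tertiary carbinol at C4 (R), a methyl-bearing C10 (S) next to the ketone, an allylic 3-methylbut-2-enoate at C8 (R) and an allylic acetate at C13. Closing a ten-membered ring head-on costs entropy and transannular strain. C4 lies 1,5 to C8 and C10 across the ring, so it cannot be steered by them in an open chain; only a small-ring template can relay C8 to C6 and C6 to C4, and C10 becomes epimerisable once C1 is a ketone. The ylidene butenolide, the two esters and the γ-hydroxy ketone will not survive alkoxides, organometallics or hydrides, so the esters must come last. The C1 carbonyl and the C5=C6 alkene are 1,5-related through C2–C3–C4, the retron of an oxy-Cope shift. Joining C1–C6 and cutting C3–C4 gives a ring-B cyclohexanol with a vinyl group on C1 and a 2-silyloxyprop-1-enyl group on C6. The planar butenolide holds the C6–O bond in the plane of C7=C11 and so forces C5 axial on ring B; the hydroxyl on C1 must then be anti to C5 for a chair to be reachable, and C5 has to be cis to the C10 methyl, which strains the bicycle.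

## Retrosynthesis

**Esters and silyl ethers.** Target 25 is cut at the C8–O acyl bond to hydroxy acetate 24, at the acetate to triol 23, and at three O–Si bonds to tris-silyl ether 22. Neither ester would survive the steps before, so both go on last, the primary C13 hydroxyl first. C8 is carried as its S epimer (reason under the C6–C5 cut), so the final esterification is run with inversion. This costs no extra step.

**C3–C4, the key cut.** In 22 the bond C3–C4 is cut and C1–C6 re-formed, which leads to cyclohexanol 19. Against closures at C5–C6 or C6–C7 this replaces a medium-ring closure by a six-membered ring, and the ring expansion itself sets C4 and the alkene geometry. The forward step asks for a concerted chair. With C5 pinned axial, a vinyl group trans to it would also be axial and antiperiplanar to it, out of reach. Therefore 19 has the C1 hydroxyl anti to C5 and the vinyl group equatorial and gauche to C5. The shift is suprafacial on C6–C5–C4, so a 6S centre and a (Z)-enol ether should give 4R.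

**C4–O and the C4 carbonyl.** The silyl enol ether of 19 comes from methyl ketone 18, and 18 from the allyl group of 17 by oxidation. An allyl group rather than a 2-oxopropyl group is carried so that only one ketone (C1) is present while C1 is built.

**C1–O and C1–C2.** Carbinol 17 is traced through allylic sulfoxide 16 to carbinol 14, and 14 to ketone 12 and vinylmagnesium bromide 13. A carbon nucleophile should add to C1 anti to the axial C6 allyl group, which gives the epimer that cannot rearrange. The C1–O bond is therefore re-formed by a [2,3] shift that delivers oxygen from the open face. This costs two steps and makes the selectivity of the vinyl addition irrelevant.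

**C6–C5.** Ketone 12 is cut to the stabilised nucleophile 10 and allyl methyl carbonate 11. The anion of 10 is flat around C6, and a C8 silyloxy group is pushed pseudoaxial by A(1,3) strain with C13. With natural 8R this would send the allyl group to the face that leads to 4S. With 8S it shields the other face and should give 6S, so C8 is set as S.

**C1–C6.** Keto lactone 10 is cut to ester 9. An ester as acyl donor gives C1 directly at the ketone level.

**C8, C13 and O–Si.** Ester 9 comes from diol 8 by silylation, 8 from ketone 7 by reagent-controlled reduction, and 7 from bromide 6 by attaching C13.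

**C7–C8 and C8–C9.** Ketone 6 is cut into dibromobutenolide 4, carbon monoxide and zinc reagent 5, made from iodide 2. Iodide 2 comes from hydroxy ester 1, which supplies C10, and 4 from mucobromic acid 3, which supplies the butenolide.

## Roads not taken

**Alternative 1:** cut C6–C7 and O–C6. The open-chain (Z)-iodo acid A2 would, under Pd(PPh3)4, CuI and Et3N, close the ten-membered ring by Sonogashira coupling and then add its carboxylate 5-exo to the alkyne to give A1. Merits: both rings form in one flask, C4, C8 and C10 are set independently on an open chain, and no strained bicycle is needed. Weak points: the ring must close through a linear C5–C6 alkyne unit inside a ten-membered ring, at high dilution and in competition with alkyne dimerisation. The vinyl iodide is tetrasubstituted, and 6-endo lactonisation is possible. In stereochemical independence this road is better than the chosen one. The chosen plan sets against it a ring made without macrocyclisation and an alkene geometry fixed by a chair.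

**Alternative 2:** cut C5=C6. Aldehyde A4 would be converted by TBSOTf and i-Pr2NEt into its 2-silyloxyfuran, whose C6 adds to the C5 aldehyde, and DBU would then eliminate to A3. Merits: it uses the innate γ-nucleophilicity of the butenolide, the aldehyde cannot enolise, C4 is set early, and the substrate is reached in about as few steps. Weak points: a medium ring closes onto a neopentyl aldehyde. The C5=C6 geometry is left to thermodynamics. C1 must be a protected carbinol that is oxidised after the sensitive ylidene is in place. The chosen plan is weaker in substrate simplicity and stronger in geometric control.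

**Alternative 3:** cut C1–C6 of decalin mesylate A6. KOt-Bu would form the C1 alkoxide and a Grob fragmentation would give A5. Merits: such fragmentations are the best-precedented stereospecific entry to (E)-cyclodecenones, and the fragmentation itself is safer than an oxy-Cope shift with these substituents. Weak points: A6 needs five contiguous stereocentres, two of them adjacent and quaternary, and a secondary mesylate between them. The antiperiplanar alignment asks for a trans-fused decalin with the C6–O bond axial, which the planar butenolide does not allow. C3–C4 must be made earlier in a separate step. The chosen plan forms C3–C4 and C4 in the ring-expanding step from a smaller precursor.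

Key step: step 14

Remark on the chemistry: the target is treated as the open 4-hydroxy-1-ketone drawn; its 1,4-hemiketal is taken to be in reversible equilibrium with it.

## Route

Step 1
Reactants: 1 methyl (S)-3-hydroxy-2-methylpropanoate
Product: 2 methyl (R)-3-iodo-2-methylpropanoate
Conditions: I2, PPh3, imidazole, CH2Cl2, 0 to 25 °C
Reagents that add atoms: iodine, II
Why: Appel-type iodination of a primary alcohol; the stereocentre is untouched and the descriptor changes only because CH2I outranks the ester carbon.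

Step 2
Reactants: 3 mucobromic acid
Product: 4 3,4-dibromofuran-2(5H)-one
Conditions: NaBH4, MeOH, 0 °C; then H2SO4, 0 to 25 °C
Reagents that add atoms: none
Why: Borohydride reduction of the open aldehyde form of the lactol followed by acid relactonisation, the usual deoxygenation of mucohalic acids.

Step 3
Reactants: 2 methyl (R)-3-iodo-2-methylpropanoate, 4 3,4-dibromofuran-2(5H)-one
Product: 6 methyl (S)-4-(4-bromo-5-oxo-2,5-dihydrofuran-3-yl)-2-methyl-4-oxobutanoate, via alkylzinc iodide 5 (not isolated)
Conditions: Zn dust (Me3SiCl, BrCH2CH2Br), DMF, 25 °C; then 4, Pd(PPh3)4 (5 mol %), CO (1 atm), THF, 25 to 40 °C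
Reagents that add atoms: carbon monoxide, [C-]#[O+]
Why: Zinc insertion gives an ester-tolerant β-zincio ester; carbonylative Negishi coupling at the more electrophilic β-bromide forms C7–C8 and C8–C9 and leaves the α-bromide for step 4.

Step 4
Reactants: 6 methyl (S)-4-(4-bromo-5-oxo-2,5-dihydrofuran-3-yl)-2-methyl-4-oxobutanoate
Product: 7 methyl (S)-4-[4-(hydroxymethyl)-5-oxo-2,5-dihydrofuran-3-yl]-2-methyl-4-oxobutanoate
Conditions: Bu3SnCH2OH, Pd(PPh3)4 (5 mol %), 1,4-dioxane, 90 °C
Reagents that add atoms: (tributylstannyl)methanol, OC[Sn](CCCC)(CCCC)CCCC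
Why: Stille hydroxymethylation of the activated α-bromo butenolide installs C13.

Step 5
Reactants: 7 methyl (S)-4-[4-(hydroxymethyl)-5-oxo-2,5-dihydrofuran-3-yl]-2-methyl-4-oxobutanoate
Product: 8 methyl (2S,4S)-4-hydroxy-4-[4-(hydroxymethyl)-5-oxo-2,5-dihydrofuran-3-yl]-2-methylbutanoate
Conditions: (R)-2-methyl-CBS-oxazaborolidine (20 mol %), BH3·SMe2 (2.2 equiv), THF, −30 °C; MeOH
Reagents that add atoms: none
Why: CBS reduction of an alkenyl ketone with the butenolide ring as the large group; the (R)-catalyst should give the 8S carbinol, the first equivalent of borane capping the primary hydroxyl.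

Step 6
Reactants: 8 methyl (2S,4S)-4-hydroxy-4-[4-(hydroxymethyl)-5-oxo-2,5-dihydrofuran-3-yl]-2-methylbutanoate
Product: 9 methyl (2S,4S)-4-(TBS-oxy)-4-[4-(TBS-oxymethyl)-5-oxo-2,5-dihydrofuran-3-yl]-2-methylbutanoate
Conditions: TBSOTf (2.5 equiv), 2,6-lutidine, CH2Cl2, −78 °C
Reagents that add atoms: tert-butyldimethylsilyl trifluoromethanesulfonate, CC(C)(C)[Si](C)(C)OS(=O)(=O)C(F)(F)F
Why: Silylation of both hydroxyls, done at once on the crude diol so that the γ-hydroxy ester does not lactonise.

Step 7
Reactants: 9 methyl (2S,4S)-4-(TBS-oxy)-4-[4-(TBS-oxymethyl)-5-oxo-2,5-dihydrofuran-3-yl]-2-methylbutanoate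
Product: 10 (4S,6S)-4-(TBS-oxy)-3-(TBS-oxymethyl)-6-methyl-5,6-dihydrobenzofuran-2,7(4H,7aH)-dione
Conditions: LiN(SiMe3)2 (2.3 equiv), THF, −78 to −20 °C; AcOH
Reagents that add atoms: none
Why: Proposed new method: γ-deprotonation gives the 2-oxidofuran, whose C6 attacks the C1 ester 6-exo-trig in a vinylogous Dieckmann condensation; acylation at C11 would give a non-enolisable quaternary β-keto lactone that can revert through methoxide, whereas the C6 product is drained as its doubly stabilised enolate, which also protects C10 from epimerisation; the closest known reaction types are the Dieckmann condensation and the γ-selective vinylogous aldol addition of butenolide dienolates.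

Step 8
Reactants: 10 (4S,6S)-4-(TBS-oxy)-3-(TBS-oxymethyl)-6-methyl-5,6-dihydrobenzofuran-2,7(4H,7aH)-dione, 11 allyl methyl carbonate
Product: 12 (4S,6S,7aS)-7a-allyl-4-(TBS-oxy)-3-(TBS-oxymethyl)-6-methyl-5,6-dihydrobenzofuran-2,7(4H,7aH)-dione
Conditions: Pd(PPh3)4 (5 mol %), THF, 0 to 25 °C
Reagents that add atoms: none
Why: Tsuji–Trost allylation of a soft, doubly stabilised carbon nucleophile, with methoxide from 11 as the only base; the flat anion holds its C8 silyloxy group pseudoaxial to avoid A(1,3) strain with C13, so the allyl group should enter C6 on the opposite face, cis to the C10 methyl (6S); an allyl group that first lands on C11 would reach C6 on the same face by Cope shift.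

Step 9
Reactants: 12 (4S,6S,7aS)-7a-allyl-4-(TBS-oxy)-3-(TBS-oxymethyl)-6-methyl-5,6-dihydrobenzofuran-2,7(4H,7aH)-dione, 13 vinylmagnesium bromide
Product: 14 (4S,6S,7S,7aS)-7a-allyl-7-hydroxy-4-(TBS-oxy)-3-(TBS-oxymethyl)-6-methyl-7-vinyl-5,6,7,7a-tetrahydrobenzofuran-2(4H)-one
Conditions: CeCl3 (1.5 equiv), THF, −78 °C; NH4Cl (aq)
Reagents that add atoms: none
Why: Organocerium 1,2-addition to the hindered, enolisable C1 ketone without epimerising C10; attack anti to the axial C6 allyl group should give mainly the epimer with vinyl trans to allyl, but either epimer serves because step 10 erases C1.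

Step 10
Reactants: 14 (4S,6S,7S,7aS)-7a-allyl-7-hydroxy-4-(TBS-oxy)-3-(TBS-oxymethyl)-6-methyl-7-vinyl-5,6,7,7a-tetrahydrobenzofuran-2(4H)-one
Product: 16 7a-allyl-4-(TBS-oxy)-3-(TBS-oxymethyl)-6-methyl-7-[2-(phenylsulfinyl)ethylidene]-5,6,7,7a-tetrahydrobenzofuran-2(4H)-one (C6, C8, C10 as in 12), via phenylsulfenate ester 15 (not isolated)
Conditions: LiN(SiMe3)2 (1.05 equiv), THF, −78 °C; PhSCl (1.1 equiv), −78 to 0 °C
Reagents that add atoms: benzenesulfenyl chloride, ClSc1ccccc1
Why: O-sulfenylation of the lithium alkoxide and Mislow–Evans [2,3] rearrangement of sulfenate 15 to the more stable allylic sulfoxide, which makes C1 trigonal.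

Step 11
Reactants: 16 7a-allyl-4-(TBS-oxy)-3-(TBS-oxymethyl)-6-methyl-7-[2-(phenylsulfinyl)ethylidene]-5,6,7,7a-tetrahydrobenzofuran-2(4H)-one
Product: 17 (4S,6S,7R,7aS)-7a-allyl-7-hydroxy-4-(TBS-oxy)-3-(TBS-oxymethyl)-6-methyl-7-vinyl-5,6,7,7a-tetrahydrobenzofuran-2(4H)-one
Conditions: P(OMe)3 (5 equiv), MeOH, 50 °C
Reagents that add atoms: none
Why: Reverse Mislow–Evans rearrangement with thiophile capture; the sulfenate that forms by oxygen delivery to the face of C1 anti to the axial C6 allyl group and the C10 methyl is cleaved by the phosphite, which should place the hydroxyl anti to C5 and the vinyl group cis to the allyl group (1R).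

Step 12
Reactants: 17 (4S,6S,7R,7aS)-7a-allyl-7-hydroxy-4-(TBS-oxy)-3-(TBS-oxymethyl)-6-methyl-7-vinyl-5,6,7,7a-tetrahydrobenzofuran-2(4H)-one
Product: 18 (4S,6S,7R,7aS)-7-hydroxy-4-(TBS-oxy)-3-(TBS-oxymethyl)-6-methyl-7a-(2-oxopropyl)-7-vinyl-5,6,7,7a-tetrahydrobenzofuran-2(4H)-one
Conditions: PdCl2 (10 mol %), CuCl (1 equiv), O2 (1 atm), DMF/H2O (7:1), 25 °C
Reagents that add atoms: water, O
Why: Tsuji–Wacker oxidation of the unhindered allyl group to the methyl ketone; the vinyl group on the tertiary carbinol carbon is hindered and deactivated by the allylic oxygen.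

Step 13
Reactants: 18 (4S,6S,7R,7aS)-7-hydroxy-4-(TBS-oxy)-3-(TBS-oxymethyl)-6-methyl-7a-(2-oxopropyl)-7-vinyl-5,6,7,7a-tetrahydrobenzofuran-2(4H)-one
Product: 19 (4S,6S,7R,7aS)-7-hydroxy-4-(TBS-oxy)-3-(TBS-oxymethyl)-6-methyl-7a-[(Z)-2-(TBS-oxy)prop-1-enyl]-7-vinyl-5,6,7,7a-tetrahydrobenzofuran-2(4H)-one
Conditions: TBSOTf (1.1 equiv), Et3N, CH2Cl2, −78 to −40 °C
Reagents that add atoms: tert-butyldimethylsilyl trifluoromethanesulfonate, CC(C)(C)[Si](C)(C)OS(=O)(=O)C(F)(F)F
Why: Soft enolisation with silyl triflate and amine avoids a free enolate that could expel the lactone carboxylate; the trisubstituted enol ether with oxygen cis to C6 is the thermodynamic isomer, and the hindered tertiary C1 hydroxyl should be silylated much more slowly at low temperature.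

Step 14
Reactants: 19 (4S,6S,7R,7aS)-7-hydroxy-4-(TBS-oxy)-3-(TBS-oxymethyl)-6-methyl-7a-[(Z)-2-(TBS-oxy)prop-1-enyl]-7-vinyl-5,6,7,7a-tetrahydrobenzofuran-2(4H)-one
Product: 22 (4R,8S,10S)-4,8,13-tris(TBS-oxy)-1-oxogermacra-5Z,7(11)-dien-12,6-olide, via potassium alkoxide 20 (not isolated), via potassium enolate 21 (not isolated)
Conditions: KH (1.5 equiv), 18-crown-6 (1.5 equiv), THF, −78 to 0 °C; AcOH, THF, −78 °C
Reagents that add atoms: none
Why: KH with 18-crown-6 gives potassium alkoxide 20; because the planar butenolide holds the C6–O bond in the plane of C7=C11, C5 is axial on ring B, the alkoxide oxygen is antiperiplanar to it and the equatorial vinyl group is gauche to it, so C3 and C4 can meet in a six-membered chair. A concerted [3,3] shift forms C3–C4 as C1–C6 breaks and gives enolate 21, which is protonated at C2 on the cold acidic quench; the closest known reaction type is the anionic oxy-Cope ring expansion of 1,2-dialkenylcyclohexanols to cyclodec-5-enones. No ring is closed; ring B is enlarged by four atoms to the ten-membered ring. C4 is the only new stereocentre: the shift is suprafacial on C6–C5–C4, so its configuration follows from the 6S centre and the (Z)-enol ether, whose oxygen sits pseudoaxial in the chair, and should be 4R whatever the C1 configuration. The C5=C6 geometry (C4 trans to C7, cis to the lactone oxygen) follows from C7 lying anti to C2 and hence pseudoequatorial in the chair. C8 and C10 are spectators; the enolate forms away from C10 and is quenched cold so that C10 is not epimerised. The step needs the concerted path to outrun retro-vinylogous-aldol cleavage of C1–C6, acyl shift of the lactone to the alkoxide and silyl transfer from the enol ether; the donor enol ether, the strain of the all-cis ring B and the stabilised enolate and conjugated ylidene butenolide of the product should favour it.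

Step 15
Reactants: 22 (4R,8S,10S)-4,8,13-tris(TBS-oxy)-1-oxogermacra-5Z,7(11)-dien-12,6-olide
Product: 23 (4R,8S,10S)-4,8,13-trihydroxy-1-oxogermacra-5Z,7(11)-dien-12,6-olide
Conditions: HF·pyridine, pyridine, THF, 0 to 25 °C
Reagents that add atoms: none
Why: Fluoride cleavage of the primary, secondary and tertiary silyl ethers; buffered HF·pyridine should spare the enol lactone and the ketone, the tertiary ether at C4 being the slowest.

Step 16
Reactants: 23 (4R,8S,10S)-4,8,13-trihydroxy-1-oxogermacra-5Z,7(11)-dien-12,6-olide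
Product: 24 (4R,8S,10S)-13-acetoxy-4,8-dihydroxy-1-oxogermacra-5Z,7(11)-dien-12,6-olide
Conditions: Ac2O (1.1 equiv), 2,4,6-collidine, CH2Cl2, −40 °C
Reagents that add atoms: acetic anhydride, CC(=O)OC(C)=O
Why: Selective acylation of the primary allylic C13 hydroxyl over the hindered secondary C8 and tertiary C4 hydroxyls with a limiting amount of anhydride and a weak base at low temperature.

Step 17
Reactants: 24 (4R,8S,10S)-13-acetoxy-4,8-dihydroxy-1-oxogermacra-5Z,7(11)-dien-12,6-olide
Product: 25 (4R,8R,10S)-13-acetoxy-4-hydroxy-8-(3-methylbut-2-enoyloxy)-1-oxogermacra-5Z,7(11)-dien-12,6-olide (CNP0186726.1)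
Conditions: 3-methylbut-2-enoic acid, PPh3, DIAD, toluene, 0 to 25 °C
Reagents that add atoms: 3-methylbut-2-enoic acid, CC(C)=CC(O)=O
Why: Mitsunobu esterification; the C8 oxyphosphonium ion is displaced by the carboxylate with inversion, turning 8S into the 8R ester, and the tertiary C4 hydroxyl does not react.

## Compound list

1 | methyl (S)-3-hydroxy-2-methylpropanoate | COC(=O)[C@@H](C)CO | starting material
2 | methyl (R)-3-iodo-2-methylpropanoate | COC(=O)[C@@H](C)CI | intermediate
3 | mucobromic acid (3,4-dibromo-5-hydroxyfuran-2(5H)-one) | O=C1OC(O)C(Br)=C1Br | starting material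
4 | 3,4-dibromofuran-2(5H)-one | O=C1OCC(Br)=C1Br | intermediate
5 | [(2R)-3-methoxy-2-methyl-3-oxopropyl]zinc iodide | COC(=O)[C@@H](C)C[Zn]I | intermediate
6 | methyl (S)-4-(4-bromo-5-oxo-2,5-dihydrofuran-3-yl)-2-methyl-4-oxobutanoate | COC(=O)[C@@H](C)CC(=O)C1=C(Br)C(=O)OC1 | intermediate
7 | methyl (S)-4-[4-(hydroxymethyl)-5-oxo-2,5-dihydrofuran-3-yl]-2-methyl-4-oxobutanoate | COC(=O)[C@@H](C)CC(=O)C1=C(CO)C(=O)OC1 | intermediate
8 | methyl (2S,4S)-4-hydroxy-4-[4-(hydroxymethyl)-5-oxo-2,5-dihydrofuran-3-yl]-2-methylbutanoate | COC(=O)[C@@H](C)C[C@H](O)C1=C(CO)C(=O)OC1 | intermediate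
9 | methyl (2S,4S)-4-(TBS-oxy)-4-[4-(TBS-oxymethyl)-5-oxo-2,5-dihydrofuran-3-yl]-2-methylbutanoate | COC(=O)[C@@H](C)C[C@H](O[Si](C)(C)C(C)(C)C)C1=C(CO[Si](C)(C)C(C)(C)C)C(=O)OC1 | intermediate
10 | (4S,6S)-4-(TBS-oxy)-3-(TBS-oxymethyl)-6-methyl-5,6-dihydrobenzofuran-2,7(4H,7aH)-dione (C7a epimers and enol in equilibrium) | CC(C)(C)[Si](C)(C)OCC1=C2[C@@H](O[Si](C)(C)C(C)(C)C)C[C@H](C)C(=O)C2OC1=O | intermediate
11 | allyl methyl carbonate | C=CCOC(=O)OC | starting material
12 | (4S,6S,7aS)-7a-allyl-4-(TBS-oxy)-3-(TBS-oxymethyl)-6-methyl-5,6-dihydrobenzofuran-2,7(4H,7aH)-dione (allyl cis to the C10 methyl, trans to the C8 silyloxy group) | CC(C)(C)[Si](C)(C)OCC1=C2[C@@H](O[Si](C)(C)C(C)(C)C)C[C@H](C)C(=O)[C@@]2(CC=C)OC1=O | intermediate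
13 | vinylmagnesium bromide | C=C[Mg]Br | starting material
14 | (4S,6S,7S,7aS)-7a-allyl-7-hydroxy-4-(TBS-oxy)-3-(TBS-oxymethyl)-6-methyl-7-vinyl-5,6,7,7a-tetrahydrobenzofuran-2(4H)-one (expected major C1 epimer, vinyl trans to allyl) | CC(C)(C)[Si](C)(C)OCC1=C2[C@@H](O[Si](C)(C)C(C)(C)C)C[C@H](C)[C@@](O)(C=C)[C@@]2(CC=C)OC1=O | intermediate
15 | O-phenylsulfenate ester of 14 | CC(C)(C)[Si](C)(C)OCC1=C2[C@@H](O[Si](C)(C)C(C)(C)C)C[C@H](C)[C@@](OSc3ccccc3)(C=C)[C@@]2(CC=C)OC1=O | intermediate
16 | 7a-allyl-4-(TBS-oxy)-3-(TBS-oxymethyl)-6-methyl-7-[2-(phenylsulfinyl)ethylidene]-5,6,7,7a-tetrahydrobenzofuran-2(4H)-one (C6, C8, C10 as in 12; alkene and sulfur isomers) | CC(C)(C)[Si](C)(C)OCC1=C2[C@@H](O[Si](C)(C)C(C)(C)C)C[C@H](C)C(=CCS(=O)c3ccccc3)[C@@]2(CC=C)OC1=O | intermediate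
17 | (4S,6S,7R,7aS)-7a-allyl-7-hydroxy-4-(TBS-oxy)-3-(TBS-oxymethyl)-6-methyl-7-vinyl-5,6,7,7a-tetrahydrobenzofuran-2(4H)-one (vinyl cis to allyl) | CC(C)(C)[Si](C)(C)OCC1=C2[C@@H](O[Si](C)(C)C(C)(C)C)C[C@H](C)[C@](O)(C=C)[C@@]2(CC=C)OC1=O | intermediate
18 | (4S,6S,7R,7aS)-7-hydroxy-4-(TBS-oxy)-3-(TBS-oxymethyl)-6-methyl-7a-(2-oxopropyl)-7-vinyl-5,6,7,7a-tetrahydrobenzofuran-2(4H)-one | CC(C)(C)[Si](C)(C)OCC1=C2[C@@H](O[Si](C)(C)C(C)(C)C)C[C@H](C)[C@](O)(C=C)[C@@]2(CC(C)=O)OC1=O | intermediate
19 | (4S,6S,7R,7aS)-7-hydroxy-4-(TBS-oxy)-3-(TBS-oxymethyl)-6-methyl-7a-[(Z)-2-(TBS-oxy)prop-1-enyl]-7-vinyl-5,6,7,7a-tetrahydrobenzofuran-2(4H)-one | CC(C)(C)[Si](C)(C)OCC1=C2[C@@H](O[Si](C)(C)C(C)(C)C)C[C@H](C)[C@](O)(C=C)[C@@]2(/C=C(/C)O[Si](C)(C)C(C)(C)C)OC1=O | intermediate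
20 | potassium alkoxide of 19 | CC(C)(C)[Si](C)(C)OCC1=C2[C@@H](O[Si](C)(C)C(C)(C)C)C[C@H](C)[C@]([O-])(C=C)[C@@]2(/C=C(/C)O[Si](C)(C)C(C)(C)C)OC1=O.[K+] | intermediate
21 | potassium C1(C2) enolate of 22 | CC(C)(C)[Si](C)(C)OCC1=C2/C(=C/[C@](C)(O[Si](C)(C)C(C)(C)C)C/C=C(/[O-])[C@@H](C)C[C@@H]2O[Si](C)(C)C(C)(C)C)OC1=O.[K+] | intermediate
22 | (4R,8S,10S)-4,8,13-tris(TBS-oxy)-1-oxogermacra-5Z,7(11)-dien-12,6-olide | CC(C)(C)[Si](C)(C)OCC1=C2/C(=C/[C@](C)(O[Si](C)(C)C(C)(C)C)CCC(=O)[C@@H](C)C[C@@H]2O[Si](C)(C)C(C)(C)C)OC1=O | intermediate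
23 | (4R,8S,10S)-4,8,13-trihydroxy-1-oxogermacra-5Z,7(11)-dien-12,6-olide | OCC1=C2/C(=C/[C@](C)(O)CCC(=O)[C@@H](C)C[C@@H]2O)OC1=O | intermediate
24 | (4R,8S,10S)-13-acetoxy-4,8-dihydroxy-1-oxogermacra-5Z,7(11)-dien-12,6-olide | CC(=O)OCC1=C2/C(=C/[C@](C)(O)CCC(=O)[C@@H](C)C[C@@H]2O)OC1=O | intermediate
25 | (4R,8R,10S)-13-acetoxy-4-hydroxy-8-(3-methylbut-2-enoyloxy)-1-oxogermacra-5Z,7(11)-dien-12,6-olide (CNP0186726.1) | CC(=O)OCC1=C2/C(=C/[C@](C)(O)CCC(=O)[C@@H](C)C[C@H]2OC(=O)C=C(C)C)OC1=O | target

## Step count and risks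

Total: 17 steps. Longest linear sequence: 16 steps (1 to 25 through steps 1 and 3–17; the branch from 3 through steps 2 and 3–17 is equally long).

**Step 7 (labelled step).** The dienolate may be acylated at C11 without reverting, or base may remove the C8 hydrogen and scramble C8, because C-acylation at the γ-carbon of a butenolide is not established. The fallback uses known chemistry and sets out from 9. The methyl ester is hydrolysed selectively with Me3SnOH to the carboxylic acid F1. This is coupled with ethanethiol (DCC, DMAP) to the S-ethyl thioester F2. Fukuyama reduction (Et3SiH, Pd/C) gives the aldehyde F3. An intramolecular vinylogous aldol addition (TBSOTf, Et3N, then BF3·OEt2) closes ring B to the hydroxy lactone F4, and oxidation with DMP returns to 10.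

**Step 14 (key step).** The alkoxide may fragment by retro-vinylogous aldol cleavage and recombine by Michael addition, which would loosen the relay to C4. The lactone may shift to the C1 oxygen, or the enol silyl group may move to the alkoxide and the freed enolate expel the lactone carboxylate; all are driven by the strain of ring B and the nucleophilicity of the naked alkoxide. The fallback sets out from 19 and avoids any alkoxide. The C1 hydroxyl is silylated with N-(trimethylsilyl)imidazole to the trimethylsilyl ether F5. Heating in 1,2-dichlorobenzene (150 to 200 °C) should bring about the neutral siloxy-Cope shift to the trimethylsilyl enol ether F6, and aqueous citric acid in THF returns to 22.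

**Step 8.** Facial selectivity may be poor if the C8 silyloxy group does not stay pseudoaxial. O-allylation is possible, and C10 may epimerise in the strained product if base builds up. The fallback sets out from 10. Allyl chloroformate and Et3N give the allyl dienol carbonate F7, and decarboxylative asymmetric allylic alkylation with Pd2(dba)3 and a tert-butyl phosphinooxazoline ligand (antipode chosen for 6S) returns to 12 under reagent control in a contact ion pair.

**Step 13.** Enolisation may occur towards C15 and give the terminal enol ether, and the C1 hydroxyl may be silylated, because C5 is neopentyl. The fallback sets out from 18. Kinetic deprotonation with LiN(i-Pr)2 (2.2 equiv) and TBSCl gives the terminal 2-silyloxyallyl isomer F8, and RuHCl(CO)(PPh3)3-catalysed double-bond migration (toluene, 80 °C) moves the alkene into the trisubstituted (Z) position and returns to 19.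

**Step 3.** Direct coupling without CO insertion, or homocoupling of the zinc reagent, may compete because the vinyl–palladium intermediate is electron-poor. The fallback sets out from 2 and 4. Zinc reagent 5 is coupled with vinyl bromide (Pd(PPh3)4) to methyl (S)-2-methylpent-4-enoate F9. Ozonolysis (O3, then Me2S) gives methyl (S)-2-methyl-4-oxobutanoate F10. Nozaki–Hiyama–Kishi coupling with 4 (CrCl2, NiCl2 cat., DMF) gives the hydroxy ester F11 as C8 epimers, and oxidation with DMP returns to 6.

**Step 17.** Elimination to a diene, SN2′ attack or no reaction may replace clean inversion at the hindered allylic C8. The fallback sets out from 24. Oxidation with DMP gives the 8-ketone F12. Luche reduction (NaBH4, CeCl3, MeOH, −78 °C), selective for the conjugated ketone, should give the 8R alcohol F13 if hydride attacks from the ring periphery. Acylation with 3-methylbut-2-enoyl chloride and pyridine returns to 25.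

## Further compounds

F1 | step 7 | (2S,4S)-4-(TBS-oxy)-4-[4-(TBS-oxymethyl)-5-oxo-2,5-dihydrofuran-3-yl]-2-methylbutanoic acid | OC(=O)[C@@H](C)C[C@H](O[Si](C)(C)C(C)(C)C)C1=C(CO[Si](C)(C)C(C)(C)C)C(=O)OC1
F2 | step 7 | S-ethyl (2S,4S)-4-(TBS-oxy)-4-[4-(TBS-oxymethyl)-5-oxo-2,5-dihydrofuran-3-yl]-2-methylbutanethioate | CCSC(=O)[C@@H](C)C[C@H](O[Si](C)(C)C(C)(C)C)C1=C(CO[Si](C)(C)C(C)(C)C)C(=O)OC1
F3 | step 7 | (2S,4S)-4-(TBS-oxy)-4-[4-(TBS-oxymethyl)-5-oxo-2,5-dihydrofuran-3-yl]-2-methylbutanal | O=C[C@@H](C)C[C@H](O[Si](C)(C)C(C)(C)C)C1=C(CO[Si](C)(C)C(C)(C)C)C(=O)OC1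
F4 | step 7 | (4S,6S)-7-hydroxy-4-(TBS-oxy)-3-(TBS-oxymethyl)-6-methyl-5,6,7,7a-tetrahydrobenzofuran-2(4H)-one (C7 and C7a epimers) | CC(C)(C)[Si](C)(C)OCC1=C2[C@@H](O[Si](C)(C)C(C)(C)C)C[C@H](C)C(O)C2OC1=O
F5 | step 14 | C1 trimethylsilyl ether of 19 | CC(C)(C)[Si](C)(C)OCC1=C2[C@@H](O[Si](C)(C)C(C)(C)C)C[C@H](C)[C@](O[Si](C)(C)C)(C=C)[C@@]2(/C=C(/C)O[Si](C)(C)C(C)(C)C)OC1=O
F6 | step 14 | C1(C2) trimethylsilyl enol ether of 22 | CC(C)(C)[Si](C)(C)OCC1=C2/C(=C/[C@](C)(O[Si](C)(C)C(C)(C)C)C/C=C(/O[Si](C)(C)C)[C@@H](C)C[C@@H]2O[Si](C)(C)C(C)(C)C)OC1=O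
F7 | step 8 | allyl (4S,6S)-4-(TBS-oxy)-3-(TBS-oxymethyl)-6-methyl-2-oxo-2,4,5,6-tetrahydrobenzofuran-7-yl carbonate | CC(C)(C)[Si](C)(C)OCC1=C2[C@@H](O[Si](C)(C)C(C)(C)C)C[C@H](C)C(OC(=O)OCC=C)=C2OC1=O
F8 | step 13 | terminal enol ether isomer of 19, 7a-[2-(TBS-oxy)prop-2-enyl] | CC(C)(C)[Si](C)(C)OCC1=C2[C@@H](O[Si](C)(C)C(C)(C)C)C[C@H](C)[C@](O)(C=C)[C@@]2(CC(=C)O[Si](C)(C)C(C)(C)C)OC1=O
F9 | step 3 | methyl (S)-2-methylpent-4-enoate | COC(=O)[C@@H](C)CC=C
F10 | step 3 | methyl (S)-2-methyl-4-oxobutanoate | COC(=O)[C@@H](C)CC=O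
F11 | step 3 | methyl (2S)-4-(4-bromo-5-oxo-2,5-dihydrofuran-3-yl)-4-hydroxy-2-methylbutanoate (C4 epimers) | COC(=O)[C@@H](C)CC(O)C1=C(Br)C(=O)OC1
F12 | step 17 | (4R,10S)-13-acetoxy-4-hydroxy-1,8-dioxogermacra-5Z,7(11)-dien-12,6-olide | CC(=O)OCC1=C2/C(=C/[C@](C)(O)CCC(=O)[C@@H](C)CC2=O)OC1=O
F13 | step 17 | (4R,8R,10S)-13-acetoxy-4,8-dihydroxy-1-oxogermacra-5Z,7(11)-dien-12,6-olide | CC(=O)OCC1=C2/C(=C/[C@](C)(O)CCC(=O)[C@@H](C)C[C@H]2O)OC1=O
A1 | alternative 1 | 8,13-bis(TBS) ether of the deacylated target | CC(C)(C)[Si](C)(C)OCC1=C2/C(=C/[C@](C)(O)CCC(=O)[C@@H](C)C[C@H]2O[Si](C)(C)C(C)(C)C)OC1=O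
A2 | alternative 1 | (Z)-3-iodo-2-(TBS-oxymethyl)alk-2-enoic acid with a terminal alkyne at C5–C6, open-chain substrate | C#C[C@](C)(O)CCC(=O)[C@@H](C)C[C@@H](O[Si](C)(C)C(C)(C)C)/C(I)=C(\CO[Si](C)(C)C(C)(C)C)C(O)=O
A3 | alternative 2 | ten-membered ylidene butenolide with C1 as silyl-protected carbinol | CC(C)(C)[Si](C)(C)OCC1=C2/C(=C/[C@](C)(O[Si](CC)(CC)CC)CC[C@H](O[Si](CC)(CC)CC)[C@@H](C)C[C@H]2O[Si](C)(C)C(C)(C)C)OC1=O
A4 | alternative 2 | butenolide with open chain ending in the C5 aldehyde | O=C[C@](C)(O[Si](CC)(CC)CC)CC[C@H](O[Si](CC)(CC)CC)[C@@H](C)C[C@@H](O[Si](C)(C)C(C)(C)C)C1=C(CO[Si](C)(C)C(C)(C)C)C(=O)OC1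
A5 | alternative 3 | tris-silyl ether of the deacylated target (C4 triethylsilyl) | CC(C)(C)[Si](C)(C)OCC1=C2/C(=C/[C@](C)(O[Si](CC)(CC)CC)CCC(=O)[C@@H](C)C[C@H]2O[Si](C)(C)C(C)(C)C)OC1=O
A6 | alternative 3 | trans-fused butenolide-decalin C1 alcohol with C5 mesylate | CC(C)(C)[Si](C)(C)OCC1=C2[C@H](O[Si](C)(C)C(C)(C)C)C[C@H](C)[C@@]3(O)CC[C@@](C)(O[Si](CC)(CC)CC)[C@@H](OS(C)(=O)=O)[C@]23OC1=O
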